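## Structural features

The target is a flavone (ring A benzo, ring C 4-pyranone, ring B a 4',5'-dimethoxyphenyl on C2) in which C3 is tied back to the C2' oxygen of ring B through C9H2–C10(=C11Me2), so that a seven-membered oxepine (ring D) is fused to rings B and C. Ring A is hexasubstituted: C5 carries OMe, C6 a prenyl group, and C7–O/C8 carry an angularly fused 2,2-dimethyl-2H-pyran. There is no stereocentre and no stereogenic double bond, because every exocyclic alkene ends in CMe2 and the chromene alkene is held cis by its ring. The fragile groups are the tetrasubstituted aryl enol ether C10=C11 (protonation at C11 leads to double-bond migration or hydrolysis) and the chromene and prenyl alkenes (acid, electrophiles, oxidants). The real difficulties are closing ring D with the isopropylidene enol ether already in its final position, and loading ring A with three different substituents without regiochemical ambiguity. Once the pyranone O1–C2 bond is opened, C3 is the central carbon of a 1,3-diketone, and C9–C10(OAr)=C11Me2 is the CH2-terminated end of a 2-aryloxy-1,1-dimethylallyl unit. The key step pairs these two: the diketone carbon C3 as soft nucleophile and C9 as the unhindered terminus of an allylpalladium cation held on the ring B oxygen, forming C3–C9 and ring D.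

## Logic of the disconnections

25 to 22: the pyranone O1–C2 bond is cut and C2 is returned to the ketone level. A 4-pyranone fused to an arene is the cyclodehydration product of an ortho-hydroxyaryl 1,3-diketone, so this exposes C3 as a diketone carbon and removes one ring. The forward step must free the C8a phenol with fluoride and dehydrate the hemiketal 24 (reached through 23) under acid too weak to protonate C10=C11.

22 to 21: the C3–C9 bond is cut (key step). This opens ring D and leaves an acyclic diketone whose ring B ether carries an allylic methyl carbonate. The forward step needs ionisation of a carbonate on a tetrasubstituted alkene, attack at CH2 rather than CMe2, carbon rather than oxygen alkylation, and a silent ring A phenol (silyl ether).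

21 to 18 + 10 (through 20): the C2–C3 bond is cut as an aldol bond, with one oxidation afterwards. An aldehyde acceptor reacts with the enolate 19 at −78 °C, where the methyl carbonate and the aryl silyl ether are inert. An ester acceptor would need warming and excess enolate in front of that carbonate. The cost is one oxidation step; the gain is two fragments of similar size joined under mild conditions.

10 to 7 (through 9 and 8): the carbonate C–O bond and the C1'–CHO bond are cut, leaving bromine at C1'. Bromine is inert to the hydride reduction that makes the allylic alcohol and to the phosphonate carbanion in the olefination. A benzoate at C1' would demand a chemoselective ester reduction and would offer that carbanion a five-membered Dieckmann closure. The forward step must perform bromine–lithium exchange in the presence of the alkoxide.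

7 to 3 + 2 + 5 (through 6 and 4), and 2 to 1: the C10=C11 bond is cut as an olefination with 5, and the aryl O–C10 bond as an O–H insertion of the carbenoid from 2. This reduces ring B to a bromophenol, a diazo phosphonate and acetone. The olefination must cope with a ketone partner.

18 to 13 + 14 (through 17, 16 and 15): the O–Si bond is cut, then the C6–prenyl bond by a retro para-Claisen–Cope to the O-prenyl ether 15. Both carbons ortho to the ether oxygen are blocked, so the allyl unit can only come to rest on the one ring carbon that bears hydrogen, and it arrives as a linear prenyl group.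

13 to 11 + 12: the chromene C–C and C–O bonds are cut as a formal [3+3] annulation of a resorcinol-type ketone with an enal. The forward step must condense at the carbon between the two hydroxyls and close onto the non-chelated oxygen.

## Other disconnections considered

Alternative 1: The cut runs through ring A. C8–C8a, C5–C6, C7–C8 and C4a–C5 are removed together, leaving the ring B/C/D pyranone as its 6-diazoacetyl derivative A1 and the prenyl-substituted siloxyalkyne A2.
- Forward step: Wolff rearrangement of A1 would give a pyranonyl ketene. [2+2] addition of A2, four-electron opening of the cyclobutenone and six-electron closure onto the future C4a should give phenol A3, with OH at C5, prenyl at C6 and OSi at C7 fixed by the mechanism.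
- In favour: ring A regiochemistry does not depend on phenol directing effects, the two oxygens emerge differentiated, and four bonds form in one operation. On ring A regiocontrol and on convergence it is the better plan.
- Against: A3 still lacks the C8 carbon. Methylation of a chelated C5 hydroxyl, desilylation and chromene annulation at C8 remain on the most advanced material. The ketene would form close to the electron-rich C10=C11 enol ether, a possible partner for an unwanted intramolecular [2+2]. The oxepine must already be present in A1, so the ring D problem is only moved to an earlier substrate, and A1 needs an acid chloride and diazoalkane sequence beside an acid-sensitive enol ether.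
- Comparison: structurally it builds a ring that the chosen plan buys and decorates in four steps. Mechanistically it replaces one ionic C–C bond formation by a pericyclic cascade with more ways to stray. In step count it is expected to be longer once A1, A2 and the post-annulation steps are counted.

Alternative 2: The cut runs through ring B. C5'–C6', C1'–C2' and C2'–C3' are removed, leaving the 2-ethynylchromone A4 (rings A and C complete, C3 carrying a 2-bromoprenyl group) and the Fischer carbene (CO)5Cr=C(OMe)C(OMe)=CH2, A5.
- Forward step: alkyne insertion into A5, CO insertion and six-electron closure (Dötz benzannulation) should give phenol A6. The large alkyne substituent ends up next to the new hydroxyl, so the C2' phenol appears where ring D must close, and an intramolecular C–O coupling with the vinyl bromide would follow.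
- In favour: the ring B oxygen pattern comes from the carbene itself. The flavone is complete before ring D is made, so neither a silyl ether nor a hemiketal dehydration is needed at the end; on that point it is the better plan. The enol ether is formed late under basic conditions, as in the chosen plan (equal on that point).
- Against: chromium is stoichiometric. The alkyne in A4 is conjugated to the chromone and electron-poor, a class for which benzannulation is less dependable. The electron-rich 4-methoxyphenol A6 must be freed from chromium without oxidation to a quinone. The subsequent coupling has to join a phenol to a tetrasubstituted vinyl bromide in a seven-membered ring. A4 needs all the ring A work of the chosen plan plus a C3 alkylation and an alkynyl chromone synthesis.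
- Comparison: structurally it assembles ring B atom by atom where the chosen plan starts from a catalogue phenol. Mechanistically it places two demanding metal-mediated steps in series. In step economy it is clearly longer.

Alternative 3: The cut is the aryl ether bond O–C2'. The precursor is the 2'-bromoflavone A7, which carries CH2–CH(OH)–C(CH3)=CH2 on C3.
- Forward step: monovalent copper (CuI, a phenanthroline ligand, Cs2CO3) should couple the secondary allylic alcohol with the aryl bromide and close ring D, giving racemic A8 with an sp3 C10 and an isopropenyl group. The double bond must then be moved into the C10=C11 position.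
- In favour: intramolecular copper-catalysed aryl ether formation to benzo-fused seven-membered rings is more routine than attack on a 2-aryloxyallyl palladium cation; on precedent for the ring closure it is the better plan. The flavone is again complete before ring D.
- Against: the coupling partner is a hindered secondary alcohol and an electron-rich, ortho-substituted bromide. The final isomerisation must convert a 1,1-disubstituted alkene into a tetrasubstituted enol ether. Metal hydride catalysts are slow for this, and the C6 prenyl and chromene alkenes are exposed to them. Base would first remove a C9 proton (vinylogous to the pyranone carbonyl) and could expel the aryloxide, reopening ring D. A stereocentre is made only to be destroyed.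
- Comparison: structurally the two plans close the same ring at different bonds. Mechanistically the chosen plan creates the isopropylidene enol ether in the ring-forming event, whereas A8 needs a further step without good precedent. Step counts to the precursors are similar, so the alternative is longer by that uncertain step.

Key step: step 13

Assumption: 3 and 11 are treated as catalogue compounds; 21 is written as the diketo tautomer and 22 and 23 as the enol on the ring B side, each standing for its tautomeric mixture.

## Route

Step 1
Reactants: 1 triethyl phosphonoacetate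
Product: 2 ethyl 2-diazo-2-(diethoxyphosphoryl)acetate
Conditions: p-ABSA, DBU, MeCN, 0 °C → rt
Reagents that add atoms: 4-acetamidobenzenesulfonyl azide, CC(=O)Nc1ccc(cc1)S(=O)(=O)N=[N+]=[N-]
Why: Regitz diazo transfer to a methylene activated by an ester and a phosphonate; DBU is basic enough to form the stabilised carbanion and the sulfonamide is removed by washing.

Step 2
Reactants: 3 2-bromo-4,5-dimethoxyphenol; 2 ethyl 2-diazo-2-(diethoxyphosphoryl)acetate
Product: 4 ethyl 2-(2-bromo-4,5-dimethoxyphenoxy)-2-(diethoxyphosphoryl)acetate (racemic)
Conditions: Rh2(OAc)4 (1 mol %), PhMe, 80 °C, slow addition of 2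
Reagents that add atoms: none
Why: Rhodium carbenoid O–H insertion of an acceptor/acceptor diazo compound into a phenol, which is faster than attack on the arene; the new stereocentre is racemic and is erased in step 3.

Step 3
Reactants: 4 ethyl 2-(2-bromo-4,5-dimethoxyphenoxy)-2-(diethoxyphosphoryl)acetate; 5 acetone
Product: 6 ethyl 2-(2-bromo-4,5-dimethoxyphenoxy)-3-methylbut-2-enoate
Conditions: NaH, THF, 0 °C; 5 (5 equiv), 0 → 50 °C
Reagents that add atoms: none
Why: Horner–Wadsworth–Emmons olefination of an α-aryloxy phosphonoacetate with a ketone; the two alkene methyls are identical, so no geometry arises, and the ortho bromine gives the carbanion no intramolecular electrophile.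

Step 4
Reactants: 6 ethyl 2-(2-bromo-4,5-dimethoxyphenoxy)-3-methylbut-2-enoate
Product: 7 2-(2-bromo-4,5-dimethoxyphenoxy)-3-methylbut-2-en-1-ol
Conditions: DIBAL-H (2.5 equiv), CH2Cl2, −78 → 0 °C; aq Rochelle salt
Reagents that add atoms: none
Why: DIBAL-H 1,2-reduction of an enoate to the allylic alcohol; the aryl bromide and the enol ether are inert, and no second carbonyl group competes.

Step 5
Reactants: 7 2-(2-bromo-4,5-dimethoxyphenoxy)-3-methylbut-2-en-1-ol
Product: 9 2-[(1-hydroxy-3-methylbut-2-en-2-yl)oxy]-4,5-dimethoxybenzaldehyde, via aryllithium alkoxide 8 (not isolated)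
Conditions: n-BuLi (2.2 equiv), THF, −78 °C; DMF, −78 → 0 °C; aq NH4Cl
Reagents that add atoms: N,N-dimethylformamide, CN(C)C=O
Why: The first equivalent of n-BuLi forms the alkoxide and the second effects bromine–lithium exchange at −78 °C; Bouveault formylation with DMF gives the aldehyde when the hemiaminal collapses on quench.

Step 6
Reactants: 9 2-[(1-hydroxy-3-methylbut-2-en-2-yl)oxy]-4,5-dimethoxybenzaldehyde
Product: 10 2-(2-formyl-4,5-dimethoxyphenoxy)-3-methylbut-2-en-1-yl methyl carbonate
Conditions: ClCO2Me, pyridine, CH2Cl2, 0 °C
Reagents that add atoms: methyl chloroformate, COC(=O)Cl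
Why: Acylation of a primary allylic alcohol by a chloroformate with pyridine as base; the aldehyde and the enol ether do not react.

Step 7
Reactants: 11 1-(2,4-dihydroxy-6-methoxyphenyl)ethan-1-one; 12 3-methylbut-2-enal
Product: 13 1-(5-hydroxy-7-methoxy-2,2-dimethyl-2H-chromen-6-yl)ethan-1-one
Conditions: pyridine, 120 °C, sealed tube
Reagents that add atoms: none
Why: Formal [3+3] chromene annulation: condensation at the ring carbon between the two hydroxyls, dehydration to an ortho-quinone methide and oxa-6π electrocyclisation onto the non-chelated oxygen; the hydroxyl chelated to the acetyl group is retained.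

Step 8
Reactants: 13 1-(5-hydroxy-7-methoxy-2,2-dimethyl-2H-chromen-6-yl)ethan-1-one; 14 1-bromo-3-methylbut-2-ene
Product: 15 1-[7-methoxy-2,2-dimethyl-5-(3-methylbut-2-en-1-yloxy)-2H-chromen-6-yl]ethan-1-one
Conditions: K2CO3, DMF, 50 °C
Reagents that add atoms: none
Why: Williamson etherification of the only phenol by SN2 displacement at a primary allylic bromide; mild carbonate base favours O-alkylation.

Step 9
Reactants: 15 1-[7-methoxy-2,2-dimethyl-5-(3-methylbut-2-en-1-yloxy)-2H-chromen-6-yl]ethan-1-one
Product: 17 1-[5-hydroxy-7-methoxy-2,2-dimethyl-8-(3-methylbut-2-en-1-yl)-2H-chromen-6-yl]ethan-1-one, via ortho-dienone 16 (not isolated)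
Conditions: PhNEt2, 195 °C, sealed tube
Reagents that add atoms: none
Why: Aromatic para-Claisen rearrangement: a [3,3] shift to a blocked ortho carbon gives dienone 16 (a transient racemic quaternary centre), and a Cope [3,3] shift relays the allyl unit to C8, the only ring carbon bearing hydrogen. The two allylic inversions restore a linear prenyl group, and tautomerisation to the chelated phenol drives the sequence.

Step 10
Reactants: 17 1-[5-hydroxy-7-methoxy-2,2-dimethyl-8-(3-methylbut-2-en-1-yl)-2H-chromen-6-yl]ethan-1-one
Product: 18 1-[5-(tert-butyldimethylsilyloxy)-7-methoxy-2,2-dimethyl-8-(3-methylbut-2-en-1-yl)-2H-chromen-6-yl]ethan-1-one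
Conditions: NaH (1.05 equiv), THF, 0 °C; TBSCl, 0 °C → rt
Reagents that add atoms: tert-butyldimethylsilyl chloride, CC(C)(C)[Si](C)(C)Cl
Why: The phenol is far more acidic than the methyl ketone, so one equivalent of NaH gives the phenoxide, which is silylated on oxygen; the silyl ether keeps this oxygen out of steps 11 to 13.

Step 11
Reactants: 18 1-[5-(tert-butyldimethylsilyloxy)-7-methoxy-2,2-dimethyl-8-(3-methylbut-2-en-1-yl)-2H-chromen-6-yl]ethan-1-one; 10 2-(2-formyl-4,5-dimethoxyphenoxy)-3-methylbut-2-en-1-yl methyl carbonate
Product: 20 2-{2-[3-ArA-1-hydroxy-3-oxopropyl]-4,5-dimethoxyphenoxy}-3-methylbut-2-en-1-yl methyl carbonate (racemic; ArA = the 6-chromenyl group of 18), via lithium enolate 19 (not isolated)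
Conditions: LDA (1.05 equiv), THF, −78 °C; 10, −78 °C; AcOH, −78 °C
Reagents that add atoms: none
Why: Aldol addition of a kinetic lithium enolate to an aldehyde; at −78 °C the aldehyde is far more electrophilic than the carbonate, and the cold acidic quench prevents retro-aldol and silyl migration. The carbinol centre is racemic and is removed in step 12.

Step 12
Reactants: 20 2-{2-[3-ArA-1-hydroxy-3-oxopropyl]-4,5-dimethoxyphenoxy}-3-methylbut-2-en-1-yl methyl carbonate
Product: 21 2-{2-[3-ArA-3-oxopropanoyl]-4,5-dimethoxyphenoxy}-3-methylbut-2-en-1-yl methyl carbonate (1,3-diketone; ArA as in 18)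
Conditions: Dess–Martin periodinane, NaHCO3, CH2Cl2, 0 °C → rt
Reagents that add atoms: none
Why: Dess–Martin oxidation of a β-hydroxy ketone to the 1,3-diketone under buffered conditions; the alkenes, enol ether, carbonate and silyl ether are inert to the periodinane.

Step 13
Reactants: 21 2-{2-[3-ArA-3-oxopropanoyl]-4,5-dimethoxyphenoxy}-3-methylbut-2-en-1-yl methyl carbonate
Product: 22 ArA [5-hydroxy-7,8-dimethoxy-2-(propan-2-ylidene)-2,3-dihydro-1-benzoxepin-4-yl] ketone (enol form of the 4-aroyl-2-isopropylidene-3,4-dihydro-1-benzoxepin-5(2H)-one; ArA as in 18)
Conditions: Pd2(dba)3 (2.5 mol %), dppe (6 mol %), THF (0.01 M), 50 °C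
Reagents that add atoms: none
Why: Zerovalent palladium from Pd2(dba)3 and dppe should coordinate the C10=C11 alkene anti to the carbonate and ionise it to a 2-aryloxy-1,1-dimethylallyl palladium cation, with loss of CO2 and methoxide. The methoxide deprotonates the 1,3-diketone, so no base is added and the only nucleophile present is the soft diketonate. Its central carbon C3 attacks the CH2 terminus C9 from the face opposite palladium, forming C3–C9 and releasing the catalyst; the closest known reaction type is the intramolecular Tsuji–Trost allylic alkylation of 1,3-dicarbonyl compounds, and 2-aryloxyallyl palladium cations of this kind are known intermediates in palladium-catalysed reactions of propargylic carbonates with phenols. Ring D closes as a seven-membered ring in an exo mode with respect to the allyl unit: C9 and the central carbon C10 lie in the ring, C11 stays outside, and the C10=C11 isopropylidene enol ether is produced directly. No stereocentre is formed, because C3 of 22 is enolised and becomes sp2 in the target. Terminus selectivity (C9 over C11, both of which would give a seven-membered ring) rests on the two methyl groups on C11; carbon over oxygen selectivity rests on the reversibility of O-allylation under palladium; the silyl ether keeps the ring A oxygen out; and 0.01 M dilution favours cyclisation over oligomerisation.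

Step 14
Reactants: 22 ArA [5-hydroxy-7,8-dimethoxy-2-(propan-2-ylidene)-2,3-dihydro-1-benzoxepin-4-yl] ketone
Product: 25 oxepinoflavone CNP0192589.0 (target; 5-methoxy-6-prenylflavone with a 2,2-dimethyl-2H-pyran fused at C7–O/C8, 4',5'-dimethoxy groups on ring B and a CH2–C(=CMe2)–O bridge from C3 to C2'), via free phenol 23 (not isolated), via hemiketal 24 (not isolated)
Conditions: TBAF, AcOH, THF, 0 °C → rt; then PPTS (20 mol %), PhMe, 50 °C
Reagents that add atoms: none
Why: Buffered fluoride cleaves the aryl silyl ether, and the freed phenol adds to the C2 ketone to give the six-membered hemiketal 24, whose C2 and C3 stereocentres are transient. PPTS-mediated dehydration across C2–C3 then forms the aromatic 4-pyranone; the acid is weak enough to spare the aryl enol ether, whose oxygen is conjugated through ring B to the pyranone.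

## Compound list

1 | triethyl phosphonoacetate | CCOC(=O)CP(=O)(OCC)OCC | starting material
2 | ethyl 2-diazo-2-(diethoxyphosphoryl)acetate | CCOC(=O)C(=[N+]=[N-])P(=O)(OCC)OCC | intermediate
3 | 2-bromo-4,5-dimethoxyphenol | COc1cc(O)c(Br)cc1OC | starting material
4 | ethyl 2-(2-bromo-4,5-dimethoxyphenoxy)-2-(diethoxyphosphoryl)acetate (racemic) | CCOC(=O)C(Oc1cc(OC)c(OC)cc1Br)P(=O)(OCC)OCC | intermediate
5 | acetone | CC(C)=O | starting material
6 | ethyl 2-(2-bromo-4,5-dimethoxyphenoxy)-3-methylbut-2-enoate | CCOC(=O)C(Oc1cc(OC)c(OC)cc1Br)=C(C)C | intermediate
7 | 2-(2-bromo-4,5-dimethoxyphenoxy)-3-methylbut-2-en-1-ol | CC(C)=C(CO)Oc1cc(OC)c(OC)cc1Br | intermediate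
8 | lithium 2-(2-lithio-4,5-dimethoxyphenoxy)-3-methylbut-2-en-1-olate | [Li]OCC(=C(C)C)Oc1cc(OC)c(OC)cc1[Li] | intermediate
9 | 2-[(1-hydroxy-3-methylbut-2-en-2-yl)oxy]-4,5-dimethoxybenzaldehyde | CC(C)=C(CO)Oc1cc(OC)c(OC)cc1C=O | intermediate
10 | 2-(2-formyl-4,5-dimethoxyphenoxy)-3-methylbut-2-en-1-yl methyl carbonate | COC(=O)OCC(=C(C)C)Oc1cc(OC)c(OC)cc1C=O | intermediate
11 | 1-(2,4-dihydroxy-6-methoxyphenyl)ethan-1-one | CC(=O)c1c(O)cc(O)cc1OC | starting material
12 | 3-methylbut-2-enal | CC(C)=CC=O | starting material
13 | 1-(5-hydroxy-7-methoxy-2,2-dimethyl-2H-chromen-6-yl)ethan-1-one | CC(=O)c1c(O)c2C=CC(C)(C)Oc2cc1OC | intermediate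
14 | 1-bromo-3-methylbut-2-ene | CC(C)=CCBr | starting material
15 | 1-[7-methoxy-2,2-dimethyl-5-(3-methylbut-2-en-1-yloxy)-2H-chromen-6-yl]ethan-1-one | CC(=O)c1c(OCC=C(C)C)c2C=CC(C)(C)Oc2cc1OC | intermediate
16 | 6-acetyl-7-methoxy-2,2-dimethyl-6-(2-methylbut-3-en-2-yl)-2H-chromen-5(6H)-one (racemic) | CC(=O)C1(C(C)(C)C=C)C(=O)C2=C(OC(C)(C)C=C2)C=C1OC | intermediate
17 | 1-[5-hydroxy-7-methoxy-2,2-dimethyl-8-(3-methylbut-2-en-1-yl)-2H-chromen-6-yl]ethan-1-one | CC(=O)c1c(O)c2C=CC(C)(C)Oc2c(CC=C(C)C)c1OC | intermediate
18 | 1-[5-(tert-butyldimethylsilyloxy)-7-methoxy-2,2-dimethyl-8-(3-methylbut-2-en-1-yl)-2H-chromen-6-yl]ethan-1-one | CC(=O)c1c(O[Si](C)(C)C(C)(C)C)c2C=CC(C)(C)Oc2c(CC=C(C)C)c1OC | intermediate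
19 | lithium enolate of 18 | C=C(O[Li])c1c(O[Si](C)(C)C(C)(C)C)c2C=CC(C)(C)Oc2c(CC=C(C)C)c1OC | intermediate
20 | 2-{2-[3-ArA-1-hydroxy-3-oxopropyl]-4,5-dimethoxyphenoxy}-3-methylbut-2-en-1-yl methyl carbonate (racemic; ArA = the 6-chromenyl group of 18) | COC(=O)OCC(=C(C)C)Oc1cc(OC)c(OC)cc1C(O)CC(=O)c1c(O[Si](C)(C)C(C)(C)C)c2C=CC(C)(C)Oc2c(CC=C(C)C)c1OC | intermediate
21 | 2-{2-[3-ArA-3-oxopropanoyl]-4,5-dimethoxyphenoxy}-3-methylbut-2-en-1-yl methyl carbonate (key-step precursor) | COC(=O)OCC(=C(C)C)Oc1cc(OC)c(OC)cc1C(=O)CC(=O)c1c(O[Si](C)(C)C(C)(C)C)c2C=CC(C)(C)Oc2c(CC=C(C)C)c1OC | intermediate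
22 | ArA [5-hydroxy-7,8-dimethoxy-2-(propan-2-ylidene)-2,3-dihydro-1-benzoxepin-4-yl] ketone (key-step product, enol form) | COc1cc2c(cc1OC)C(O)=C(CC(=C(C)C)O2)C(=O)c1c(O[Si](C)(C)C(C)(C)C)c2C=CC(C)(C)Oc2c(CC=C(C)C)c1OC | intermediate
23 | desilylated 22 (free C8a phenol, enol form) | COc1cc2c(cc1OC)C(O)=C(CC(=C(C)C)O2)C(=O)c1c(O)c2C=CC(C)(C)Oc2c(CC=C(C)C)c1OC | intermediate
24 | 2-hydroxyflavanone hemiketal of 23 (O1–C2 closed; C2/C3 diastereomers, racemic) | COc1cc2c(cc1OC)C3(O)Oc4c5c(c(CC=C(C)C)c(OC)c4C(=O)C3CC(=C(C)C)O2)OC(C)(C)C=C5 | intermediate
25 | oxepinoflavone CNP0192589.0 | COc1cc2c(cc1OC)-c1oc3c4c(c(CC=C(C)C)c(OC)c3c(=O)c1CC(=C(C)C)O2)OC(C)(C)C=C4 | target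

## Step count and least certain steps

Total: 14 steps. Longest linear sequence: 10 steps (steps 1 to 6, then 11 to 14); the ring A branch (steps 7 to 10) joins at step 11.

Step 13 (key step). The most likely failure is slow ionisation: the carbonate sits on a tetrasubstituted, electron-rich alkene that binds zerovalent palladium poorly, so the catalyst may decay before turnover. O-allylation or attack at the CMe2 terminus may compete once the cation forms. The fallback drops the metal and closes the ring by an SN2 alkylation. It sets out from 9, which is converted without allylic transposition (MsCl, LiCl, 2,4,6-collidine, DMF, 0 °C) into 2-[(1-chloro-3-methylbut-2-en-2-yl)oxy]-4,5-dimethoxybenzaldehyde F1. Addition of enolate 19 (from 18, as in step 11) should give the chloro β-hydroxy ketone F2, and Dess–Martin oxidation the chloro 1,3-diketone F3. Cs2CO3 in MeCN at high dilution should then C-alkylate the diketone intramolecularly, and the route is rejoined at 22.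

Step 3. The hindered, stabilised phosphonate carbanion may add too slowly to an enolisable ketone, so that proton transfer and self-condensation of acetone consume the reagents. The fallback builds the same alkene by cross-coupling and sets out from 3. Alkylation with ethyl 2-chloro-3-oxobutanoate (K2CO3, acetone, reflux) gives ethyl 2-(2-bromo-4,5-dimethoxyphenoxy)-3-oxobutanoate F4. Enol triflation (NaH, PhNTf2, THF) gives ethyl (E)-2-(2-bromo-4,5-dimethoxyphenoxy)-3-(trifluoromethylsulfonyloxy)but-2-enoate F5; either geometry would serve. Methyl coupling (MeMgBr, Fe(acac)3 5 mol %, THF/NMP, −30 °C) should replace the triflate and spare the aryl bromide, rejoining the route at 6.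

Step 7. Condensation at the ring carbon next to the methoxy group, or electrocyclisation onto the chelated oxygen, would give regioisomeric chromenes. The fallback replaces the condensation by a sigmatropic route and sets out from 11. Selective alkylation of the non-chelated hydroxyl (3-chloro-3-methylbut-1-yne, K2CO3, KI, CuI cat., acetone, reflux) gives 1-[2-hydroxy-6-methoxy-4-(2-methylbut-3-yn-2-yloxy)phenyl]ethan-1-one F6. Heating in PhNEt2 (190 °C) should trigger the aryl propargyl Claisen rearrangement, hydrogen shift and 6π closure. Bond fixation by the chelated ketone is expected to direct the shift to the carbon between the two oxygens, rejoining the route at 13.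

Step 9. The sequence may stall at the dienone stage or lose material by thermal fragmentation (deacetylation of the dienone, opening of the chromene) at 195 °C. The fallback is a direct Friedel–Crafts prenylation that sets out from 13: 2-methylbut-3-en-2-ol and BF3·OEt2 in dioxane at rt should alkylate C8, the only free ring carbon and para to the phenol. This rejoins the route at 17 without a new intermediate, at the price of a modest conversion expected for this reaction type.

Step 14. During the acid stage the C10=C11 enol ether may be protonated, leading to double-bond migration or hydrolysis; at the fluoride stage a retro-Claisen cleavage of the 2-substituted diketone is possible if the medium becomes basic. The fallback removes the acid: from 22, buffered desilylation as above, isolation of 24, then MsCl and Et3N (CH2Cl2, 0 °C → rt). The C2 methanesulfonate of 24 F7 should undergo base-mediated elimination across C2–C3, as in the standard dehydration of β-hydroxy ketones, rejoining the route at 25.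

## Further compounds

F1 | step 13 | 2-[(1-chloro-3-methylbut-2-en-2-yl)oxy]-4,5-dimethoxybenzaldehyde | CC(C)=C(CCl)Oc1cc(OC)c(OC)cc1C=O
F2 | step 13 | chloro β-hydroxy ketone (20 with CH2Cl in place of CH2OCO2Me; racemic) | ClCC(=C(C)C)Oc1cc(OC)c(OC)cc1C(O)CC(=O)c1c(O[Si](C)(C)C(C)(C)C)c2C=CC(C)(C)Oc2c(CC=C(C)C)c1OC
F3 | step 13 | chloro 1,3-diketone (21 with CH2Cl in place of CH2OCO2Me) | ClCC(=C(C)C)Oc1cc(OC)c(OC)cc1C(=O)CC(=O)c1c(O[Si](C)(C)C(C)(C)C)c2C=CC(C)(C)Oc2c(CC=C(C)C)c1OC
F4 | step 3 | ethyl 2-(2-bromo-4,5-dimethoxyphenoxy)-3-oxobutanoate (racemic) | CCOC(=O)C(Oc1cc(OC)c(OC)cc1Br)C(C)=O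
F5 | step 3 | ethyl (E)-2-(2-bromo-4,5-dimethoxyphenoxy)-3-(trifluoromethylsulfonyloxy)but-2-enoate | CCOC(=O)/C(Oc1cc(OC)c(OC)cc1Br)=C(/C)OS(=O)(=O)C(F)(F)F
F6 | step 7 | 1-[2-hydroxy-6-methoxy-4-(2-methylbut-3-yn-2-yloxy)phenyl]ethan-1-one | CC(=O)c1c(O)cc(OC(C)(C)C#C)cc1OC
F0 | step 9 | none | none
F7 | step 14 | C2 methanesulfonate of hemiketal 24 (C2/C3 diastereomers, racemic) | COc1cc2c(cc1OC)C3(OS(C)(=O)=O)Oc4c5c(c(CC=C(C)C)c(OC)c4C(=O)C3CC(=C(C)C)O2)OC(C)(C)C=C5
A1 | alternative 1 | 6-(diazoacetyl)pyran-4-one fused at C2/C3 to the 7,8-dimethoxy-2-isopropylidene benzoxepine (rings B, C and D without ring A) | COc1cc2c(cc1OC)-c1oc(C(=O)C=[N+]=[N-])cc(=O)c1CC(=C(C)C)O2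
A2 | alternative 1 | 5-methyl-1-(triisopropylsilyloxy)hex-4-en-1-yne | CC(C)=CCC#CO[Si](C(C)C)(C(C)C)C(C)C
A3 | alternative 1 | 5-hydroxy-6-prenyl-7-(triisopropylsilyloxy) oxepinoflavone with C8 unsubstituted | COc1cc2c(cc1OC)-c1oc3cc(O[Si](C(C)C)(C(C)C)C(C)C)c(CC=C(C)C)c(O)c3c(=O)c1CC(=C(C)C)O2
A4 | alternative 2 | 2-ethynylchromone with rings A and C complete and a 2-bromoprenyl group on C3 | C#Cc1oc2c3c(c(CC=C(C)C)c(OC)c2c(=O)c1CC(Br)=C(C)C)OC(C)(C)C=C3
A5 | alternative 2 | pentacarbonyl[methoxy(1-methoxyethenyl)methylidene]chromium, (CO)5Cr=C(OMe)C(OMe)=CH2 | COC(=C)C(OC)=[Cr](=C=O)(=C=O)(=C=O)(=C=O)=C=O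
A6 | alternative 2 | 2'-hydroxy-4',5'-dimethoxyflavone carrying the C3 2-bromoprenyl group | COc1cc(O)c(cc1OC)-c1oc2c3c(c(CC=C(C)C)c(OC)c2c(=O)c1CC(Br)=C(C)C)OC(C)(C)C=C3
A7 | alternative 3 | 2'-bromo-4',5'-dimethoxyflavone carrying CH2–CH(OH)–C(CH3)=CH2 on C3 (racemic) | COc1cc(Br)c(cc1OC)-c1oc2c3c(c(CC=C(C)C)c(OC)c2c(=O)c1CC(O)C(C)=C)OC(C)(C)C=C3
A8 | alternative 3 | oxepinoflavone with a C10 isopropenyl group (racemic allylic ether isomer of the target) | COc1cc2c(cc1OC)-c1oc3c4c(c(CC=C(C)C)c(OC)c3c(=O)c1CC(C(C)=C)O2)OC(C)(C)C=C4
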